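**Retrosynthetic overview**
- The target comes from its 3',4'-bis-silyl ether. That ether comes from one acyclic C9 chain that closes twice in one flask, first ring C and then ring A.
- Ring C closes when the carbinol OH adds to the C8a ketone with loss of MeOH. Ring A closes when an acylketene, unmasked from a tert-butyl β-keto ester, forms the C4a–C5 bond.
- O1 is bonded to C8a before ring A exists. The geranyl carbon therefore ends up para to O1 (C6), and no 6/8 mixture can form.
- The chain comes from a C8–C8a Claisen union of the dianion of tert-butyl 2-geranylacetoacetate with an (S)-4-methoxy-5,6-dihydropyran-2-one.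
- The lactone comes from an asymmetric hetero-Diels–Alder reaction of silylated 5-hydroxyvanillin with Brassard's diene, which sets C2. Ring order: sacrificial lactone (opened), then ring C, then ring A. Ring B is bought.

Assumption: 5-hydroxyvanillin, methyl (E)-3-methoxybut-2-enoate, tert-butyl acetoacetate and geranyl bromide are taken as catalogue chemicals, and the labels O1 and C2–C8a are flavanone numbering applied to all intermediates.

**Step 1**
Reactants: 1 3,4-dihydroxy-5-methoxybenzaldehyde
Product: 2 3,4-bis(tert-butyldimethylsilyloxy)-5-methoxybenzaldehyde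
Conditions: TBSCl (2.5 equiv), imidazole (5 equiv), DMF, 23 °C
Reagents that add atoms: tert-butyldimethylsilyl chloride, CC(C)(C)[Si](C)(C)Cl
Why: Imidazole-promoted O-silylation (Corey protocol) masks the acidic catechol against the Lewis acid, dianion and ketene chemistry ahead, and aryl TBS ethers can be removed at the end with fluoride and no base.

**Step 2**
Reactants: 3 methyl (E)-3-methoxybut-2-enoate
Product: 4 1,3-dimethoxy-1-(trimethylsilyloxy)buta-1,3-diene (Brassard's diene)
Conditions: LDA (1.1 equiv, commercial solution), THF, −78 °C; TMSCl, −78 → 23 °C; distil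
Reagents that add atoms: chlorotrimethylsilane, C[Si](C)(C)Cl
Why: Kinetic γ-deprotonation of the vinylogous carbonate followed by O-silylation of the extended enolate (silyl ketene acetal formation) gives the diene, and its ketene acetal geometry does not matter later.

**Step 3**
Reactants: 2 3,4-bis(tert-butyldimethylsilyloxy)-5-methoxybenzaldehyde; 4 Brassard's diene
Product: 6 (6S)-6-[3,4-bis(tert-butyldimethylsilyloxy)-5-methoxyphenyl]-4-methoxy-5,6-dihydro-2H-pyran-2-one, via silyl aldol adduct 5 (not isolated)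
Conditions: Ti(OiPr)4 (10 mol %), (S)-BINOL (11 mol %), 4 Å MS, PhMe, −20 °C; then TFA (10 mol %), CH2Cl2, 0 °C; recrystallise
Reagents that add atoms: none
Why: In this catalytic asymmetric hetero-Diels–Alder reaction of Brassard's diene (stepwise vinylogous Mukaiyama aldol, then lactonisation), the (S)-BINOL–titanium complex directs the diene terminus to the Si face of the aldehyde, as in other Ti/BINOL additions to ArCHO, which sets the (S) carbinol that becomes C2, and one recrystallisation of the lactone raises the ee.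

**Step 4**
Reactants: 7 tert-butyl acetoacetate; 8 geranyl bromide
Product: 9 tert-butyl (4E)-2-acetyl-5,9-dimethyldeca-4,8-dienoate (tert-butyl 2-geranylacetoacetate, racemic)
Conditions: NaH (1.0 equiv), THF, 0 °C; 8 (0.9 equiv), 0 → 23 °C
Reagents that add atoms: none
Why: In this acetoacetic ester alkylation, SN2 attack on the primary allylic bromide keeps the E alkene, and the new α-centre is labile and becomes sp2 in ring A, so its configuration is irrelevant.

**Step 5**
Reactants: 6 (6S)-lactone; 9 tert-butyl 2-geranylacetoacetate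
Product: 11 tert-butyl (6E,9S)-9-[3,4-bis(tert-butyldimethylsilyloxy)-5-methoxyphenyl]-2-[(2E)-3,7-dimethylocta-2,6-dienyl]-9-hydroxy-7-methoxy-3,5-dioxonon-6-enoate, via dilithio dianion 10 (not isolated)
Conditions: 9 (2.2 equiv), LDA (4.5 equiv, commercial solution), THF, −78 → 0 °C; 6, −78 → −20 °C; AcOH quench; rapid chromatography (excess 9 recovered)
Reagents that add atoms: none
Why: In this Huckin–Weiler acylation of a β-keto ester dianion, the γ-carbon (C8) adds 1,2 to the lactone carbonyl (C8a), the ring opens to the alkoxide, the new 1,3-diketone is deprotonated at once so over-addition stops, and the C2–O1 bond is untouched so the (S) centre is kept.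

**Step 6**
Reactants: 11 acyclic hydroxy methoxy-enone diketo ester (keto/enol/lactol and C6 epimers, all of which converge)
Product: 14 (2S)-2-[3,4-bis(tert-butyldimethylsilyloxy)-5-methoxyphenyl]-6-[(2E)-3,7-dimethylocta-2,6-dienyl]-5,7-dihydroxychroman-4-one, via dihydropyranone 12 (not isolated), via acylketene 13 (not isolated)
Conditions: TFA (5 mol %), PhMe (0.01 M), 23 °C, 2 h; then reflux (110 °C) through a Soxhlet thimble of 4 Å MS/K2CO3, 3 h
Reagents that add atoms: none
Why: Proposed new method: at 23 °C the C2 hydroxyl adds to the C8a ketone, the lactol ionises to a 4-methoxydihydropyrylium ion, and the released water returns at C4 and expels MeOH (a Stork–Danheiser-type 1,3-carbonyl transposition, i.e. the usual δ-hydroxy-1,3-dicarbonyl to 2,3-dihydro-4-pyranone closure), so ring C (12) is formed and the C8a oxygen is blocked against 2-pyrone formation before any ketene exists; at reflux the volatile acid, MeOH and t-BuOH are trapped in the thimble, the tert-butyl β-keto ester loses t-BuOH by retro-ene fragmentation (thermal acylketene generation as in transacetoacetylation), and 13 as its C7 enol is a dienylketene whose only six-membered option is C5–C4a bonding (6π electrocyclisation and tautomerisation as in the last stage of a Danheiser benzannulation, formally the biomimetic Claisen closure of a tetraketide), which gives ring A with geranyl fixed at C6, while no bond to C2 is made or broken and no base is present, so the (S) centre is carried through.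

**Step 7**
Reactants: 14 bis-TBS flavanone
Product: 15 (2S)-2-(3,4-dihydroxy-5-methoxyphenyl)-6-[(2E)-3,7-dimethylocta-2,6-dienyl]-5,7-dihydroxychroman-4-one (CNP0110161.1)
Conditions: Et3N·3HF (4 equiv), THF, 0 → 23 °C
Reagents that add atoms: none
Why: In this fluoride desilylation, the slightly acidic reagent cleaves aryl silyl ethers without base, so the retro-oxa-Michael racemisation of C2 is avoided and the geranyl alkenes are untouched.

**Compound list**
1 | 3,4-dihydroxy-5-methoxybenzaldehyde | COc1cc(C=O)cc(O)c1O | starting material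
2 | 3,4-bis(tert-butyldimethylsilyloxy)-5-methoxybenzaldehyde | COc1cc(C=O)cc(O[Si](C)(C)C(C)(C)C)c1O[Si](C)(C)C(C)(C)C | intermediate
3 | methyl (E)-3-methoxybut-2-enoate | COC(=O)/C=C(/OC)C | starting material
4 | 1,3-dimethoxy-1-(trimethylsilyloxy)buta-1,3-diene | C=C(OC)C=C(OC)O[Si](C)(C)C | intermediate
5 | methyl (2E,5S)-5-[3,4-bis(tert-butyldimethylsilyloxy)-5-methoxyphenyl]-3-methoxy-5-(trimethylsilyloxy)pent-2-enoate | COC(=O)/C=C(/OC)C[C@H](O[Si](C)(C)C)c1cc(OC)c(O[Si](C)(C)C(C)(C)C)c(O[Si](C)(C)C(C)(C)C)c1 | intermediate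
6 | (6S)-6-[3,4-bis(tert-butyldimethylsilyloxy)-5-methoxyphenyl]-4-methoxy-5,6-dihydro-2H-pyran-2-one | COC1=CC(=O)O[C@@H](C1)c1cc(OC)c(O[Si](C)(C)C(C)(C)C)c(O[Si](C)(C)C(C)(C)C)c1 | intermediate
7 | tert-butyl acetoacetate | CC(=O)CC(=O)OC(C)(C)C | starting material
8 | geranyl bromide | BrC/C=C(\C)CCC=C(C)C | starting material
9 | tert-butyl (4E)-2-acetyl-5,9-dimethyldeca-4,8-dienoate (racemic) | CC(=O)C(C/C=C(\C)CCC=C(C)C)C(=O)OC(C)(C)C | intermediate
10 | dilithio dianion of 9 | [Li+].[Li+].C=C([O-])C(C/C=C(\C)CCC=C(C)C)=C([O-])OC(C)(C)C | intermediate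
11 | tert-butyl (6E,9S)-9-[3,4-bis(tert-butyldimethylsilyloxy)-5-methoxyphenyl]-2-geranyl-9-hydroxy-7-methoxy-3,5-dioxonon-6-enoate (epimers at C-2 of the chain) | CC(C)(C)OC(=O)C(C/C=C(\C)CCC=C(C)C)C(=O)CC(=O)/C=C(/OC)C[C@H](O)c1cc(OC)c(O[Si](C)(C)C(C)(C)C)c(O[Si](C)(C)C(C)(C)C)c1 | intermediate
12 | tert-butyl 4-{(2S)-2-[3,4-bis(tert-butyldimethylsilyloxy)-5-methoxyphenyl]-4-oxo-3,4-dihydro-2H-pyran-6-yl}-2-geranyl-3-oxobutanoate | CC(C)(C)OC(=O)C(C/C=C(\C)CCC=C(C)C)C(=O)CC1=CC(=O)C[C@@H](c2cc(OC)c(O[Si](C)(C)C(C)(C)C)c(O[Si](C)(C)C(C)(C)C)c2)O1 | intermediate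
13 | acylketene from 12 (geranyl on the ketene carbon C6, ketene carbonyl carbon C5) | O=C=C(C/C=C(\C)CCC=C(C)C)C(=O)CC1=CC(=O)C[C@@H](c2cc(OC)c(O[Si](C)(C)C(C)(C)C)c(O[Si](C)(C)C(C)(C)C)c2)O1 | intermediate
14 | (2S)-2-[3,4-bis(tert-butyldimethylsilyloxy)-5-methoxyphenyl]-6-geranyl-5,7-dihydroxychroman-4-one | COc1cc([C@@H]2CC(=O)c3c(cc(O)c(C/C=C(\C)CCC=C(C)C)c3O)O2)cc(O[Si](C)(C)C(C)(C)C)c1O[Si](C)(C)C(C)(C)C | intermediate
15 | (2S)-2-(3,4-dihydroxy-5-methoxyphenyl)-6-geranyl-5,7-dihydroxychroman-4-one | COc1cc([C@@H]2CC(=O)c3c(cc(O)c(C/C=C(\C)CCC=C(C)C)c3O)O2)cc(O)c1O | target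

**Total steps:** 7.
**Longest linear sequence:** 5 (steps 1, 3, 5, 6, 7).

**Three steps most likely to fail**

Step 6. Three things can go wrong:
- The C7 enol of 11 may close onto C4 to give a γ-pyrone before O1 reaches C8a.
- The α-branched tert-butyl ester may lose t-BuOH slowly.
- The ee may erode at 110 °C.

The fallback sets out from 6 and 8 and comes back at 14. It makes the same ketene by thiophilic activation at room temperature instead of by heat. Commercial S-tert-butyl 3-oxobutanethioate is alkylated with 8 (NaH, THF) to S-tert-butyl 2-geranyl-3-oxobutanethioate F1. LDA (2 equiv) converts it into its dilithio dianion F2, which opens 6 to the thioester analogue of 11 F3. TFA (5 mol %, PhMe, 23 °C) closes ring C to the dihydropyranone thioester F4. AgO2CCF3 with Na2HPO4, added to the same flask at 23 °C, removes the thiolate and releases ketene 13, which closes to 14.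

Step 5. The dianion may deprotonate C3 of 6, and E1cB loss of the lactone carboxylate would then give an achiral dienoic acid. It may also displace the 4-methoxy group by 1,4-addition. The fallback sets out from 6 and comes back at 11. It uses an acyclic, O-blocked acyl donor that has no carboxylate leaving group. Me(MeO)NH·HCl/AlMe3 (CH2Cl2, 0 °C) opens 6 to the hydroxy Weinreb amide F5, and TESCl/imidazole gives its triethylsilyl ether F6. Dianion 10 is acylated by F6 through the chelated tetrahedral intermediate to give the O-triethylsilyl ether of 11 F7. AcOH/THF/H2O then frees the carbinol to give 11.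

Step 3. The electron-rich, bulky aldehyde may react slowly or with only moderate ee under Ti/BINOL catalysis. The fallback sets out from 2 and comes back at 6. It replaces the cycloaddition with a copper-catalysed vinylogous aldol addition followed by a ketene lactonisation. 2,2,6-Trimethyl-4H-1,3-dioxin-4-one is converted (LDA, TMSCl) into the dioxinone silyl dienolate F8. Cu(OTf)2/Tol-BINAP/Bu4N[Ph3SiF2] (2 mol %, THF, −78 °C, ligand antipode chosen for Si-face attack) adds F8 to 2 and, after acidic work-up, gives the (S)-hydroxy dioxinone F9. A short reflux in toluene expels acetone, and the hydroxyl traps the acylketene to give the (S)-keto lactone F10. Me2SO4/K2CO3 in acetone O-methylates the enol to 6.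

**Further compounds**
F1 | step 6 | S-tert-butyl 2-geranyl-3-oxobutanethioate | CC(=O)C(C/C=C(\C)CCC=C(C)C)C(=O)SC(C)(C)C
F2 | step 6 | dilithio dianion of F1 | [Li+].[Li+].C=C([O-])C(C/C=C(\C)CCC=C(C)C)=C([O-])SC(C)(C)C
F3 | step 6 | S-tert-butyl (6E,9S)-9-[3,4-bis(tert-butyldimethylsilyloxy)-5-methoxyphenyl]-2-geranyl-9-hydroxy-7-methoxy-3,5-dioxonon-6-enethioate | CC(C)(C)SC(=O)C(C/C=C(\C)CCC=C(C)C)C(=O)CC(=O)/C=C(/OC)C[C@H](O)c1cc(OC)c(O[Si](C)(C)C(C)(C)C)c(O[Si](C)(C)C(C)(C)C)c1
F4 | step 6 | S-tert-butyl 4-{(2S)-2-[3,4-bis(tert-butyldimethylsilyloxy)-5-methoxyphenyl]-4-oxo-3,4-dihydro-2H-pyran-6-yl}-2-geranyl-3-oxobutanethioate | CC(C)(C)SC(=O)C(C/C=C(\C)CCC=C(C)C)C(=O)CC1=CC(=O)C[C@@H](c2cc(OC)c(O[Si](C)(C)C(C)(C)C)c(O[Si](C)(C)C(C)(C)C)c2)O1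
F5 | step 5 | (2E,5S)-5-[3,4-bis(tert-butyldimethylsilyloxy)-5-methoxyphenyl]-5-hydroxy-N,3-dimethoxy-N-methylpent-2-enamide | CON(C)C(=O)/C=C(/OC)C[C@H](O)c1cc(OC)c(O[Si](C)(C)C(C)(C)C)c(O[Si](C)(C)C(C)(C)C)c1
F6 | step 5 | (2E,5S)-5-[3,4-bis(tert-butyldimethylsilyloxy)-5-methoxyphenyl]-N,3-dimethoxy-N-methyl-5-(triethylsilyloxy)pent-2-enamide | CON(C)C(=O)/C=C(/OC)C[C@H](O[Si](CC)(CC)CC)c1cc(OC)c(O[Si](C)(C)C(C)(C)C)c(O[Si](C)(C)C(C)(C)C)c1
F7 | step 5 | O-triethylsilyl ether of 11 | CC(C)(C)OC(=O)C(C/C=C(\C)CCC=C(C)C)C(=O)CC(=O)/C=C(/OC)C[C@H](O[Si](CC)(CC)CC)c1cc(OC)c(O[Si](C)(C)C(C)(C)C)c(O[Si](C)(C)C(C)(C)C)c1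
F8 | step 3 | 2,2-dimethyl-4-methylidene-6-(trimethylsilyloxy)-4H-1,3-dioxine | C=C1C=C(O[Si](C)(C)C)OC(C)(C)O1
F9 | step 3 | 6-{(2S)-2-[3,4-bis(tert-butyldimethylsilyloxy)-5-methoxyphenyl]-2-hydroxyethyl}-2,2-dimethyl-4H-1,3-dioxin-4-one | CC1(C)OC(=O)C=C(C[C@H](O)c2cc(OC)c(O[Si](C)(C)C(C)(C)C)c(O[Si](C)(C)C(C)(C)C)c2)O1
F10 | step 3 | (6S)-6-[3,4-bis(tert-butyldimethylsilyloxy)-5-methoxyphenyl]oxane-2,4-dione | O=C1CC(=O)O[C@@H](C1)c1cc(OC)c(O[Si](C)(C)C(C)(C)C)c(O[Si](C)(C)C(C)(C)C)c1
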